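**Strategy.** Everything rests on opening ring C (the pyranone) at O1–C2 and C4–C4a, one oxidation level up, as the flavone. The key step exploits the 1,3-relationship of the ring A oxygen O1 and the ortho carbon C4a: 3,5-dimethoxyphenol is an O,C-bisnucleophile with two equivalent ortho carbons, and ethyl 3,4,5-trimethoxybenzoylacetate is the matching bis-electrophile (ester carbon becomes C4, aryl ketone carbon becomes C2). One thermal annulation of these two unprotected, commercial components acylates the ring carbon and closes the aryl enol ether. The lone stereocentre C2 is then set by catalytic asymmetric hydrogenation of C2=C3, and the over-reduced C4 carbinol is re-oxidised.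

Key step: step 1

Assumption: the (R,R) antipode of the NHC ligand is written for the 2S series and is exchanged for (S,S) if a test run shows the opposite sense; carbinol 6 is drawn 2,4-cis, its C4 configuration being erased in step 3, and any ketone left by incomplete carbonyl reduction in step 2 is already 7 and passes through step 3 unchanged.

Step 1
Reactants: 1 3,5-dimethoxyphenol; 2 ethyl 3-oxo-3-(3,4,5-trimethoxyphenyl)propanoate
Product: 5 5,7-dimethoxy-2-(3,4,5-trimethoxyphenyl)-4H-chromen-4-one, via aroylketene 3 (not isolated), via 2-hydroxyaryl 1,3-diketone 4 (not isolated)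
Conditions: 2 (2 equiv), neat melt, N2 sweep (EtOH and H2O distilled off), 240 °C
Reagents that add atoms: none
Why: Mentzer-type thermal chromone annulation (the Simonis mode of phenol/β-keto ester condensation), the closest known reaction type being the melt condensation of phloroglucinol-type phenols with aroylacetates to 5,7-dioxygenated flavones. At 240 °C 2 should lose ethanol to aroylketene 3, which is captured by the phenol OH and delivered (O-acylation followed by thermal ortho acyl shift, or OH-assisted direct attack) to the adjacent ring carbon, forming C4–C4a in the 2-hydroxyaryl 1,3-diketone 4. The chelated ortho OH of 4 then adds to the aryl ketone carbon in a 6-exo-trig closure of ring C, and loss of water forms O1–C2 and the aromatic 4-pyranone, which makes the sequence irreversible. No stereocentre is created: C2 is left trigonal on purpose, to be set in step 2. The step needs ortho- rather than para-C-acylation and chromone rather than coumarin (Pechmann) closure; the two ortho carbons of 1 are equivalent through the mirror plane of the phenol, delivery through the OH favours them, and the acid-free melt keeps the ring carbon from attacking the aryl ketone.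

Step 2
Reactants: 5 5,7-dimethoxy-2-(3,4,5-trimethoxyphenyl)-4H-chromen-4-one
Product: 6 (2S,4S)-5,7-dimethoxy-2-(3,4,5-trimethoxyphenyl)-3,4-dihydro-2H-chromen-4-ol (2,4-cis flavan-4-ol)
Conditions: [Ru(cod)(2-methylallyl)2] (5 mol %), (R,R)-SINpEt·HBF4 (1,3-bis[(R)-1-(naphthalen-1-yl)ethyl]-4,5-dihydroimidazolium tetrafluoroborate, 10 mol %), KOtBu (15 mol %), H2 (100 bar), toluene, 40 °C
Reagents that add atoms: none
Why: Ru–NHC-catalysed asymmetric hydrogenation of flavones is a known reaction type in which the chiral bis(NHC) ruthenium hydride should add H2 to one enantioface of the C2=C3 bond (catalyst control sets C2 as S) and then reduce the ketone from the face anti to the C2 aryl group to the 2,4-cis carbinol, so that no base-labile β-aryloxy ketone lingers in the basic medium.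

Step 3
Reactants: 6 (2S,4S)-5,7-dimethoxy-2-(3,4,5-trimethoxyphenyl)-3,4-dihydro-2H-chromen-4-ol
Product: 7 (2S)-5,7-dimethoxy-2-(3,4,5-trimethoxyphenyl)-2,3-dihydro-4H-chromen-4-one (target)
Conditions: Dess–Martin periodinane (1.3 equiv), pyridine (4 equiv), CH2Cl2, 0 °C to rt
Reagents that add atoms: none
Why: Dess–Martin oxidation of a secondary benzylic alcohol under pyridine-buffered, non-enolising conditions should return the C4 ketone without touching C2 (no acid to ionise the electron-rich benzylic carbinol, no base strong enough for retro-oxa-Michael ring opening), so the 2S configuration set in step 2 is carried into the target.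

**Compound list**

1 | 3,5-dimethoxyphenol | COc1cc(O)cc(OC)c1 | starting material
2 | ethyl 3-oxo-3-(3,4,5-trimethoxyphenyl)propanoate (ethyl 3,4,5-trimethoxybenzoylacetate) | CCOC(=O)CC(=O)c1cc(OC)c(OC)c(OC)c1 | starting material
3 | 3-oxo-3-(3,4,5-trimethoxyphenyl)prop-1-en-1-one (aroylketene) | O=C=CC(=O)c1cc(OC)c(OC)c(OC)c1 | intermediate
4 | 1-(2-hydroxy-4,6-dimethoxyphenyl)-3-(3,4,5-trimethoxyphenyl)propane-1,3-dione | COc1cc(O)c(C(=O)CC(=O)c2cc(OC)c(OC)c(OC)c2)c(OC)c1 | intermediate
5 | 5,7-dimethoxy-2-(3,4,5-trimethoxyphenyl)-4H-chromen-4-one (pentamethoxyflavone) | COc1cc(OC)c2c(c1)OC(=CC2=O)c1cc(OC)c(OC)c(OC)c1 | intermediate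
6 | (2S,4S)-5,7-dimethoxy-2-(3,4,5-trimethoxyphenyl)-3,4-dihydro-2H-chromen-4-ol | COc1cc(OC)c2c(c1)O[C@H](c1cc(OC)c(OC)c(OC)c1)C[C@@H]2O | intermediate
7 | (2S)-5,7-dimethoxy-2-(3,4,5-trimethoxyphenyl)-2,3-dihydro-4H-chromen-4-one | COc1cc(OC)c2c(c1)O[C@H](c1cc(OC)c(OC)c(OC)c1)CC2=O | target

**Totals**

Total step count: 3. Longest linear sequence: 3 steps.

**Steps most likely to fail**

First, step 1 (key annulation). What may go wrong: C-acylation para to the hydroxyl (between the two methoxy groups), which cannot cyclise; Pechmann-type closure to the 4-arylcoumarin; and self-condensation of the aroylketene. The fallback sets out from 2 and replaces 1 by phloroglucinol (commercial, Oc1cc(O)cc(O)c1) in the same kind of melt. All three ring carbons of the triol are equivalent and each lies between two hydroxyls, so every C-acylation is productive. The melt should pass through 1-(2,4,6-trihydroxyphenyl)-3-(3,4,5-trimethoxyphenyl)propane-1,3-dione F1 (not isolated) to 5,7-dihydroxy-2-(3,4,5-trimethoxyphenyl)-4H-chromen-4-one F2. Exhaustive O-methylation (MeI in excess, K2CO3, DMF, 50 °C) should then give 5, where the route is rejoined.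

Second, step 2 (asymmetric hydrogenation). What may go wrong: incomplete discrimination of the C2=C3 enantiofaces, or partial racemisation of the transient flavanone by base-induced ring opening to the 2'-hydroxychalcone before the carbonyl is reduced. The fallback replaces enantioface selection by kinetic resolution as the source of enantiopurity. It sets out from scalemic 6, which is oxidised as in step 3. The scalemic ketone is then submitted to asymmetric transfer hydrogenation ([Cp*RhCl(TsDPEN)], antipode matched to the 2R ketone, HCO2H/Et3N, EtOAc, rt). This should reduce the minor 2R enantiomer to (2R,4R)-5,7-dimethoxy-2-(3,4,5-trimethoxyphenyl)-3,4-dihydro-2H-chromen-4-ol F3, which is removed by chromatography, and leave 7 in high enantiomeric purity; the route is rejoined at 7.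

Third, step 3 (oxidation). What may go wrong: ionisation of the doubly oxygen-activated benzylic C4 carbinol (dehydration to the flav-3-ene, oligomerisation) on handling or under the oxidant, or over-oxidation back to 5. The fallback avoids the carbinol altogether. It sets out from 5 and uses CuH-catalysed asymmetric conjugate reduction, a known reaction type for chromones and β,β-disubstituted enones (Cu(OAc)2·H2O, DTBM-SEGPHOS antipode matched to 2S, polymethylhydrosiloxane, t-BuOH, toluene, 0 °C to rt). Hydride should be delivered to C2 only and the copper enolate protonated in situ, giving 7 directly and rejoining the route at 7; this fallback makes no new compound (F0).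

**Further compounds**

F1 | step 1 | 1-(2,4,6-trihydroxyphenyl)-3-(3,4,5-trimethoxyphenyl)propane-1,3-dione | Oc1cc(O)c(C(=O)CC(=O)c2cc(OC)c(OC)c(OC)c2)c(O)c1
F2 | step 1 | 5,7-dihydroxy-2-(3,4,5-trimethoxyphenyl)-4H-chromen-4-one | Oc1cc(O)c2c(c1)OC(=CC2=O)c1cc(OC)c(OC)c(OC)c1
F3 | step 2 | (2R,4R)-5,7-dimethoxy-2-(3,4,5-trimethoxyphenyl)-3,4-dihydro-2H-chromen-4-ol | COc1cc(OC)c2c(c1)O[C@@H](c1cc(OC)c(OC)c(OC)c1)C[C@H]2O
F0 | step 3 | none | none
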